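The whole plan depends on cutting the C4a–C8a bond of the middle ring A (C4a, C5, C6, C7, C8, C8a). That ring has oxygen on C5, C7 and C8a and carbon on C8 (top C4) and C4a (middle C4, bound to bottom C8), so a 3,5,7-triketo ester branched at its α-carbon maps onto it atom for atom. In one operation a magnesium alkoxide opens a 2-pyrone and the freed chain closes by Claisen condensation. The aromatic ring thus appears between the two flavan units with three distinguishable oxygens. The precursor is a 4-benzyloxy-2-pyrone with benzylated epicatechin (through C4β) at C3 and the bottom-unit aroylmethyl group at C6. Ring C is then built on the ketone carbon.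

Key step: step 11

Remark on the chemistry: top = the unit with free 3-OH, and middle and bottom = the two 3-O-galloyl units; flavan numbering is used inside each unit, and β is the face of the C4 interflavan bonds (trans to O3); centres that are erased later (carbinol carbons of 13 and 18, anomeric C2 of 22 and 23) form as mixtures and are drawn without configuration; 19, 24, 31 and the pyrrolidine catalyst are assumed to be purchasable.

Step 1
Reactants: 1 (−)-epicatechin
Product: 2 5,7,3',4'-tetra-O-benzyl-(−)-epicatechin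
Conditions: BnBr (4.2 equiv), K2CO3, DMF, 0 °C to rt
Reagents that add atoms: benzyl bromide BrCc1ccccc1
Why: Williamson etherification: K2CO3 deprotonates only the four phenols, so the secondary 3-OH stays free for later differentiation and the C2 and C3 centres of the chiral-pool material are carried on unchanged.

Step 2
Reactants: 2 5,7,3',4'-tetra-O-benzyl-(−)-epicatechin
Product: 3 4β-(2-ethoxyethoxy)-5,7,3',4'-tetra-O-benzylepicatechin
Conditions: DDQ (2 equiv), 2-ethoxyethanol (5 equiv), CH2Cl2, rt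
Reagents that add atoms: 2-ethoxyethanol CCOCCO
Why: DDQ benzylic oxidation: hydride abstraction at C4 gives a cation stabilised by the 5,7-dialkoxy ring A, and the alcohol adds from the β face, anti to the pseudo-axial 3-OH, which sets the new C4 centre 3,4-trans.

Step 3
Reactants: 3 4β-(2-ethoxyethoxy)-5,7,3',4'-tetra-O-benzylepicatechin
Product: 4 4β-(2-ethoxyethoxy)-3,5,7,3',4'-penta-O-benzylepicatechin
Conditions: NaH, BnBr, Bu4NI (cat.), DMF, 0 °C to rt
Reagents that add atoms: benzyl bromide BrCc1ccccc1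
Why: Williamson etherification of the secondary alkoxide, to which the base-stable C4 ether is inert; benzyl on O3 marks this oxygen as the one that ends as free hydroxyl, while the two future gallate oxygens will carry silyl groups.

Step 4
Reactants: 4 4β-(2-ethoxyethoxy)-3,5,7,3',4'-penta-O-benzylepicatechin; 5 4-hydroxy-6-methyl-2H-pyran-2-one (triacetic acid lactone)
Product: 6 4-hydroxy-6-methyl-3-(penta-O-benzylepicatechin-4β-yl)-2-pyrone
Conditions: 5 (4 equiv), BF3·OEt2 (0.3 equiv), CH2Cl2–1,4-dioxane, 0 °C to rt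
Reagents that add atoms: none
Why: Friedel–Crafts-type C-alkylation of an enolic 1,3-dicarbonyl compound by a benzylic cation: BF3·OEt2 ionises the C4 ether, the nucleophilic C3 of 5 (in excess, to outrun self-condensation of 4) attacks from the β face anti to the pseudo-axial 3-OBn group as in all epicatechin C4 couplings, which sets top C4 as 3,4-trans, and any O-alkylated material re-ionises under the acid.

Step 5
Reactants: 6 4-hydroxy-6-methyl-3-(penta-O-benzylepicatechin-4β-yl)-2-pyrone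
Product: 7 4-benzyloxy-6-methyl-3-(penta-O-benzylepicatechin-4β-yl)-2-pyrone
Conditions: BnBr, K2CO3, DMF, rt
Reagents that add atoms: benzyl bromide BrCc1ccccc1
Why: O-alkylation of the vinylogous acid (the pyrone 4-OH) with a soft halide and carbonate base, conditions that give 4-alkoxy-2-pyrones in preference to 2-alkoxy-4-pyrones; this benzyl group becomes the C7 ether of the middle unit.

Step 6
Reactants: 2 5,7,3',4'-tetra-O-benzyl-(−)-epicatechin
Product: 8 8-bromo-5,7,3',4'-tetra-O-benzylepicatechin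
Conditions: NBS (1.0 equiv), CH2Cl2, −78 °C to rt
Reagents that add atoms: N-bromosuccinimide O=C1CCC(=O)N1Br
Why: Electrophilic aromatic bromination with one equivalent of NBS at low temperature, which on benzylated flavan-3-ols goes to C8, the most nucleophilic ring A position, and so fixes the site of the later interflavan carbon.

Step 7
Reactants: 8 8-bromo-5,7,3',4'-tetra-O-benzylepicatechin
Product: 9 8-bromo-5,7,3',4'-tetra-O-benzyl-3-O-TBS-epicatechin
Conditions: TBSCl, imidazole, DMF, rt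
Reagents that add atoms: tert-butyldimethylsilyl chloride CC(C)(C)[Si](C)(C)Cl
Why: Imidazole-promoted silylation of the secondary alcohol gives an ether that survives the organolithium, alkoxide, hydride and mild Lewis acid steps and can be removed by fluoride in the presence of benzyl ethers.

Step 8
Reactants: 9 8-bromo-5,7,3',4'-tetra-O-benzyl-3-O-TBS-epicatechin
Product: 11 5,7,3',4'-tetra-O-benzyl-3-O-TBS-epicatechin-8-carbaldehyde, via 8-lithio flavan 10 (not isolated)
Conditions: n-BuLi, THF, −78 °C; then DMF, −78 to 0 °C; aq NH4Cl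
Reagents that add atoms: N,N-dimethylformamide CN(C)C=O
Why: Bromine–lithium exchange followed by formylation of the aryllithium with DMF; at −78 °C the exchange is faster than any metalation of benzylic ether positions, and the stereocentres are remote from the anion.

Step 9
Reactants: 7 4-benzyloxy-6-methyl-3-(penta-O-benzylepicatechin-4β-yl)-2-pyrone; 11 5,7,3',4'-tetra-O-benzyl-3-O-TBS-epicatechin-8-carbaldehyde
Product: 13 4-benzyloxy-3-(top-4β-yl)-6-[2-hydroxy-2-(bottom-8-yl)ethyl]-2-pyrone, via 6-lithiomethyl pyrone 12 (not isolated)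
Conditions: LiN(i-Pr)2 (1.1 equiv), THF, −78 °C; then 11; AcOH quench at −78 °C
Reagents that add atoms: none
Why: Vinylogous aldol addition: with pyrone C3 blocked by the top unit, LiN(i-Pr)2 can only remove a proton from the 6-methyl group, and the dienolate adds through that carbon to the aldehyde, which is chosen over an amide or ester acyl donor because a carbonyl group between two ortho oxygens accepts a stabilised nucleophile reliably only at the aldehyde level; the carbinol centre forms without control and is erased in step 10.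

Step 10
Reactants: 13 4-benzyloxy-3-(top-4β-yl)-6-[2-hydroxy-2-(bottom-8-yl)ethyl]-2-pyrone
Product: 14 4-benzyloxy-3-(penta-O-benzylepicatechin-4β-yl)-6-[2-oxo-2-(tetra-O-benzyl-3-O-TBS-epicatechin-8-yl)ethyl]-2-pyrone
Conditions: Dess–Martin periodinane, NaHCO3, CH2Cl2, 0 °C to rt
Reagents that add atoms: none
Why: Dess–Martin oxidation of the secondary benzylic alcohol under buffered conditions, which spare the acid-labile electron-rich carbinol from dehydration to the styrylpyrone and leave the silyl and benzyl ethers alone.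

Step 11
Reactants: 14 4-benzyloxy-3-(penta-O-benzylepicatechin-4β-yl)-6-[2-oxo-2-(tetra-O-benzyl-3-O-TBS-epicatechin-8-yl)ethyl]-2-pyrone
Product: 16 [4-benzyloxy-2,6-dihydroxy-3-(top-4β-yl)phenyl] (bottom-8-yl) ketone (middle C7-OBn C5-OH C8a-OH), via ring-opened benzyl ester 15 (not isolated)
Conditions: Mg(OCH2Ph)2 (5 equiv, from (n-Bu)2Mg and PhCH2OH), PhCH2OH–toluene, 80 °C; then 1 M HCl, 0 °C
Reagents that add atoms: none
Why: Benzyloxide adds to the lactone carbonyl (pyrone C2) and ring opening gives 15 as a magnesium chelate of its 5,7-diketone and ester, in which the former pyrone C4 oxygen survives as a benzyl enol ether and the double-bond geometry inherited from the ring keeps ester and chain cis; the doubly activated methylene C6 (future C4a) then attacks the ester carbon (future C8a), benzyloxide leaves and two enolisations aromatise the ring. The closest known reaction type is the magnesium alkoxide-induced recyclisation of 6-(2-oxoalkyl)-2-pyrones and of 3,5,7-triketo esters to acylphloroglucinols. The one new ring closes in a 6-(enolexo)-exo-trig mode and no stereocentre is formed, while the five resident ones carry no acidic hydrogen and stay untouched. The step needs Claisen instead of aldol folding, which the substrate secures: the enol ether removes the chain C3 carbonyl, the flavanyl group makes chain C2 a carbon that could not aromatise after attack on the aryl ketone, and magnesium ties diketonate and ester oxygens together so that C6 and C1 meet. It also needs three distinguishable oxygens, and these follow from the pyrone: C7 keeps its benzyl group, C8a-OH (former lactone carbonyl) lies beside the top unit and C5-OH (former ring oxygen) lies beside C6-H. Benzyloxide replaces methoxide because addition–elimination at the vinylogous ester carbon would otherwise exchange the C7 benzyl ether for a methyl ether that hydrogenolysis cannot remove, whereas with Mg(OCH2Ph)2 this exchange is degenerate.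

Step 12
Reactants: 16 [4-benzyloxy-2,6-dihydroxy-3-(top-4β-yl)phenyl] (bottom-8-yl) ketone
Product: 17 [4,6-bis(benzyloxy)-2-hydroxy-3-(top-4β-yl)phenyl] (bottom-8-yl) ketone (C5-OBn C8a-OH)
Conditions: BnBr (1.05 equiv), K2CO3, DMF, 0 °C to rt
Reagents that add atoms: benzyl bromide BrCc1ccccc1
Why: Williamson etherification under kinetic control with one equivalent of halide: the C5 phenoxide has only C6-H as outer neighbour whereas the C8a phenoxide is buried beside the top flavanyl group, so benzylation should take place at O5 and leave O8a for ring C.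

Step 13
Reactants: 17 [4,6-bis(benzyloxy)-2-hydroxy-3-(top-4β-yl)phenyl] (bottom-8-yl) ketone
Product: 18 [4,6-bis(benzyloxy)-2-hydroxy-3-(top-4β-yl)phenyl](bottom-8-yl)methanol
Conditions: LiAlH4, THF, 0 °C; H2O then aq NaOH work-up
Reagents that add atoms: none
Why: Hydride reduction of a diaryl ketone: LiAlH4 first forms the aluminium phenoxide at O8a and delivers hydride from there to the crowded carbonyl group at a temperature at which the alkoxide does not yet eliminate (no over-reduction to the diarylmethane); the carbinol centre forms without control and vanishes in step 14.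

Step 14
Reactants: 18 [4,6-bis(benzyloxy)-2-hydroxy-3-(top-4β-yl)phenyl](bottom-8-yl)methanol; 19 (tert-butyldimethylsilyloxy)acetaldehyde
Product: 22 middle-unit lactol 5,7-bis(benzyloxy)-4β-(bottom-8-yl)-3α-(TBS-oxy)-8-(top-4β-yl)chroman-2-ol (3,4-trans), via o-quinone methide 20 (not isolated), via silyloxy enamine 21 (not isolated)
Conditions: 19 (3 equiv), (S)-2-[diphenyl(trimethylsilyloxy)methyl]pyrrolidine (20 mol %), 4-nitrobenzoic acid (20 mol %), CH2Cl2, 0 °C to rt
Reagents that add atoms: none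
Why: Enamine-catalysed formal [4+2] cycloaddition (Michael addition then hemiacetal formation) of an aldehyde to an o-quinone methide: the weak acid dehydrates the very electron-rich carbinol to 20, whose E geometry (bottom unit turned away from the carbonyl oxygen) is the only one that leaves the methide carbon open, the E enamine 21 is shielded on one face by the diphenyl(silyloxy)methyl group so that C3 is set by the catalyst, the synclinal approach that keeps the enamine nitrogen near the quinone methide oxygen sets C4 syn in the open chain and therefore 3,4-trans in the ring, the sense of both centres being the one this (S)-catalyst gives in aldehyde–nitroalkene Michael additions, and hydrolysis of the N,O-aminal by the released water returns the catalyst and leaves 22.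

Step 15
Reactants: 22 middle-unit lactol
Product: 23 middle-unit lactol acetate (2-acetoxy-3α-TBS-oxy-4β-aryl chroman)
Conditions: Ac2O, pyridine, DMAP (cat.), CH2Cl2, 0 °C
Reagents that add atoms: acetic anhydride CC(=O)OC(C)=O
Why: Acetylation of the hemiacetal hydroxyl group turns C2 into an ionisable acetal centre; the ring form reacts because the open form would expose only the hindered O8a phenol, and both anomers serve equally.

Step 16
Reactants: 24 4-bromocatechol
Product: 25 4-bromo-1,2-bis(benzyloxy)benzene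
Conditions: BnBr, K2CO3, DMF, rt
Reagents that add atoms: benzyl bromide BrCc1ccccc1
Why: Williamson etherification of both phenols gives the ring B building block in the same protecting-group pattern as the other two catechol rings.

Step 17
Reactants: 25 4-bromo-1,2-bis(benzyloxy)benzene
Product: 28 potassium [3,4-bis(benzyloxy)phenyl]trifluoroborate, via aryllithium 26 (not isolated), via lithium aryltriisopropoxyborate 27 (not isolated)
Conditions: n-BuLi, THF, −78 °C; B(Oi-Pr)3, −78 °C to rt; aq KHF2, MeOH, rt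
Reagents that add atoms: triisopropyl borate CC(C)OB(OC(C)C)OC(C)C; potassium hydrogen difluoride [K+].[F-].F
Why: Bromine–lithium exchange, borylation of the aryllithium and fluoride exchange with KHF2 is the standard route to crystalline, storable aryltrifluoroborates.

Step 18
Reactants: 23 middle-unit lactol acetate; 28 potassium [3,4-bis(benzyloxy)phenyl]trifluoroborate
Product: 29 penta-O-benzylepicatechin-(4β→8)-tetra-O-benzyl-3-O-TBS-epicatechin-(4β→8)-tetra-O-benzyl-3-O-TBS-epicatechin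
Conditions: 28 (2 equiv), BF3·OEt2 (2 equiv), CH2Cl2, −40 to 0 °C; aq NaHCO3
Reagents that add atoms: none
Why: Lewis acid-mediated substitution of a cyclic acetal acetate by an aryltrifluoroborate (C-aryl glycosylation type): the aryl group reaches the C2 oxocarbenium carbon along the pseudo-axial trajectory of the half-chair that has O3 and the C4 aryl group pseudo-equatorial, which is the α face anti to the bulky bottom unit (the β face is closed by that unit in either half-chair), so that C2 is set 2,4-trans and hence 2,3-cis, and the non-participating silyl ether on O3 avoids the 1,2-trans delivery that an ester could impose.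

Step 19
Reactants: 29 protected trimer bis(TBS ether)
Product: 30 protected trimer with free middle and bottom 3-OH
Conditions: Bu4NF, THF, rt to 45 °C; aq NH4Cl
Reagents that add atoms: none
Why: Fluoride-induced cleavage of both secondary silyl ethers in one operation, driven by the Si–F bond, with no effect on benzyl ethers, interflavan bonds or stereocentres.

Step 20
Reactants: 30 protected trimer with free middle and bottom 3-OH; 31 3,4,5-tris(benzyloxy)benzoic acid
Product: 32 protected trimer 3-O-(middle) and 3-O-(bottom) bis(tri-O-benzylgallate)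
Conditions: 31 (3 equiv), DCC, DMAP, CH2Cl2, rt
Reagents that add atoms: none
Why: Steglich esterification: DMAP-catalysed acyl transfer from the O-acylisourea esterifies both free secondary alcohols at once with retention, while top O3 is still benzylated.

Step 21
Reactants: 32 protected trimer bis(tri-O-benzylgallate)
Product: 33 epicatechin-(4β→8)-epicatechin 3-O-gallate-(4β→8)-epicatechin 3-O-gallate (CNP0279403.1)
Conditions: H2 (1 atm), Pd(OH)2/C, THF–MeOH–H2O, rt
Reagents that add atoms: none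
Why: Catalytic hydrogenolysis of all nineteen benzyl ethers over Pd(OH)2/C under neutral conditions, which leave gallate esters, the C2–O1 bonds and the 4→8 interflavan bonds of procyanidins intact.

Compound list

1 | (−)-epicatechin, (2R,3R) | O[C@@H]1Cc2c(O)cc(O)cc2O[C@@H]1c1ccc(O)c(O)c1 | starting material
2 | 5,7,3',4'-tetra-O-benzyl-(−)-epicatechin, free 3-OH | O1[C@H](c8ccc(OCc9ccccc9)c(OCc9ccccc9)c8)[C@H](O)Cc2c(OCc9ccccc9)cc(OCc9ccccc9)cc21 | intermediate
3 | 4β-(2-ethoxyethoxy)-5,7,3',4'-tetra-O-benzylepicatechin, 2,3-cis-3,4-trans | O1[C@H](c8ccc(OCc9ccccc9)c(OCc9ccccc9)c8)[C@H](O)[C@@H](OCCOCC)c2c(OCc9ccccc9)cc(OCc9ccccc9)cc21 | intermediate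
4 | 4β-(2-ethoxyethoxy)-3,5,7,3',4'-penta-O-benzylepicatechin | O1[C@H](c8ccc(OCc9ccccc9)c(OCc9ccccc9)c8)[C@H](OCc9ccccc9)[C@@H](OCCOCC)c2c(OCc9ccccc9)cc(OCc9ccccc9)cc21 | intermediate
5 | 4-hydroxy-6-methyl-2H-pyran-2-one (triacetic acid lactone) | Cc1cc(O)cc(=O)o1 | starting material
6 | 4-hydroxy-6-methyl-3-(penta-O-benzylepicatechin-4β-yl)-2-pyrone | O1[C@H](c8ccc(OCc9ccccc9)c(OCc9ccccc9)c8)[C@H](OCc9ccccc9)[C@@H](C3=C(O)C=C(C)OC3=O)c2c(OCc9ccccc9)cc(OCc9ccccc9)cc21 | intermediate
7 | 4-benzyloxy-6-methyl-3-(penta-O-benzylepicatechin-4β-yl)-2-pyrone | O1[C@H](c8ccc(OCc9ccccc9)c(OCc9ccccc9)c8)[C@H](OCc9ccccc9)[C@@H](C3=C(OCc9ccccc9)C=C(C)OC3=O)c2c(OCc9ccccc9)cc(OCc9ccccc9)cc21 | intermediate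
8 | 8-bromo-5,7,3',4'-tetra-O-benzylepicatechin | Brc5c(OCc9ccccc9)cc(OCc9ccccc9)c6c5O[C@H](c8ccc(OCc9ccccc9)c(OCc9ccccc9)c8)[C@H](O)C6 | intermediate
9 | 8-bromo-5,7,3',4'-tetra-O-benzyl-3-O-TBS-epicatechin | Brc5c(OCc9ccccc9)cc(OCc9ccccc9)c6c5O[C@H](c8ccc(OCc9ccccc9)c(OCc9ccccc9)c8)[C@H](O[Si](C)(C)C(C)(C)C)C6 | intermediate
10 | 8-lithio-5,7,3',4'-tetra-O-benzyl-3-O-TBS-epicatechin | [Li]c5c(OCc9ccccc9)cc(OCc9ccccc9)c6c5O[C@H](c8ccc(OCc9ccccc9)c(OCc9ccccc9)c8)[C@H](O[Si](C)(C)C(C)(C)C)C6 | intermediate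
11 | 5,7,3',4'-tetra-O-benzyl-3-O-TBS-epicatechin-8-carbaldehyde | O=Cc5c(OCc9ccccc9)cc(OCc9ccccc9)c6c5O[C@H](c8ccc(OCc9ccccc9)c(OCc9ccccc9)c8)[C@H](O[Si](C)(C)C(C)(C)C)C6 | intermediate
12 | 4-benzyloxy-6-(lithiomethyl)-3-(penta-O-benzylepicatechin-4β-yl)-2-pyrone | O1[C@H](c8ccc(OCc9ccccc9)c(OCc9ccccc9)c8)[C@H](OCc9ccccc9)[C@@H](C3=C(OCc9ccccc9)C=C(C[Li])OC3=O)c2c(OCc9ccccc9)cc(OCc9ccccc9)cc21 | intermediate
13 | 4-benzyloxy-3-(top-4β-yl)-6-[2-hydroxy-2-(bottom-8-yl)ethyl]-2-pyrone, carbinol epimers | O1[C@H](c8ccc(OCc9ccccc9)c(OCc9ccccc9)c8)[C@H](OCc9ccccc9)[C@@H](C3=C(OCc9ccccc9)C=C(CC(O)c5c(OCc9ccccc9)cc(OCc9ccccc9)c6c5O[C@H](c8ccc(OCc9ccccc9)c(OCc9ccccc9)c8)[C@H](O[Si](C)(C)C(C)(C)C)C6)OC3=O)c2c(OCc9ccccc9)cc(OCc9ccccc9)cc21 | intermediate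
14 | key-step precursor: 4-benzyloxy-2-pyrone with the top unit (C4β) at C3 and the bottom-unit aroylmethyl group at C6 | O1[C@H](c8ccc(OCc9ccccc9)c(OCc9ccccc9)c8)[C@H](OCc9ccccc9)[C@@H](C3=C(OCc9ccccc9)C=C(CC(=O)c5c(OCc9ccccc9)cc(OCc9ccccc9)c6c5O[C@H](c8ccc(OCc9ccccc9)c(OCc9ccccc9)c8)[C@H](O[Si](C)(C)C(C)(C)C)C6)OC3=O)c2c(OCc9ccccc9)cc(OCc9ccccc9)cc21 | intermediate
15 | benzyl 3-benzyloxy-5,7-dioxo-7-(bottom-8-yl)-2-(top-4β-yl)hept-2-enoate, ester carbon and C4 methylene cis (shown in neutral form, present as magnesium chelate) | O1[C@H](c8ccc(OCc9ccccc9)c(OCc9ccccc9)c8)[C@H](OCc9ccccc9)[C@@H](/C(C(=O)OCc9ccccc9)=C(\OCc9ccccc9)CC(=O)CC(=O)c5c(OCc9ccccc9)cc(OCc9ccccc9)c6c5O[C@H](c8ccc(OCc9ccccc9)c(OCc9ccccc9)c8)[C@H](O[Si](C)(C)C(C)(C)C)C6)c2c(OCc9ccccc9)cc(OCc9ccccc9)cc21 | intermediate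
16 | key-step product: 4-benzyloxy-2,6-dihydroxybenzophenone linking top unit (on C8) and bottom unit (through the C4 carbonyl) | O1[C@H](c8ccc(OCc9ccccc9)c(OCc9ccccc9)c8)[C@H](OCc9ccccc9)[C@@H](c3c(OCc9ccccc9)cc(O)c(C(=O)c5c(OCc9ccccc9)cc(OCc9ccccc9)c6c5O[C@H](c8ccc(OCc9ccccc9)c(OCc9ccccc9)c8)[C@H](O[Si](C)(C)C(C)(C)C)C6)c3O)c2c(OCc9ccccc9)cc(OCc9ccccc9)cc21 | intermediate
17 | C5-O-benzyl ether of 16, C8a-OH free | O1[C@H](c8ccc(OCc9ccccc9)c(OCc9ccccc9)c8)[C@H](OCc9ccccc9)[C@@H](c3c(OCc9ccccc9)cc(OCc9ccccc9)c(C(=O)c5c(OCc9ccccc9)cc(OCc9ccccc9)c6c5O[C@H](c8ccc(OCc9ccccc9)c(OCc9ccccc9)c8)[C@H](O[Si](C)(C)C(C)(C)C)C6)c3O)c2c(OCc9ccccc9)cc(OCc9ccccc9)cc21 | intermediate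
18 | o-hydroxybenzhydrol from 17, carbinol epimers | O1[C@H](c8ccc(OCc9ccccc9)c(OCc9ccccc9)c8)[C@H](OCc9ccccc9)[C@@H](c3c(OCc9ccccc9)cc(OCc9ccccc9)c(C(O)c5c(OCc9ccccc9)cc(OCc9ccccc9)c6c5O[C@H](c8ccc(OCc9ccccc9)c(OCc9ccccc9)c8)[C@H](O[Si](C)(C)C(C)(C)C)C6)c3O)c2c(OCc9ccccc9)cc(OCc9ccccc9)cc21 | intermediate
19 | (tert-butyldimethylsilyloxy)acetaldehyde | O=CCO[Si](C)(C)C(C)(C)C | starting material
20 | (E)-o-quinone methide (C8a=O, C4a=C4, bottom unit anti to C8a) | O1[C@H](c8ccc(OCc9ccccc9)c(OCc9ccccc9)c8)[C@H](OCc9ccccc9)[C@@H](C3=C(OCc9ccccc9)C=C(OCc9ccccc9)/C(=C\c5c(OCc9ccccc9)cc(OCc9ccccc9)c6c5O[C@H](c8ccc(OCc9ccccc9)c(OCc9ccccc9)c8)[C@H](O[Si](C)(C)C(C)(C)C)C6)C3=O)c2c(OCc9ccccc9)cc(OCc9ccccc9)cc21 | intermediate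
21 | (E)-enamine of 19 and (S)-2-[diphenyl(trimethylsilyloxy)methyl]pyrrolidine | CC(C)(C)[Si](C)(C)O/C=C/N1CCC[C@H]1C(c1ccccc1)(c1ccccc1)O[Si](C)(C)C | intermediate
22 | middle-unit lactol: chroman-2-ol with 3α-OTBS and 4β-(bottom-8-yl), 3,4-trans, C2 anomers | O1[C@H](c8ccc(OCc9ccccc9)c(OCc9ccccc9)c8)[C@H](OCc9ccccc9)[C@@H](c3c(OCc9ccccc9)cc(OCc9ccccc9)c4c3OC(O)[C@H](O[Si](C)(C)C(C)(C)C)[C@H]4c5c(OCc9ccccc9)cc(OCc9ccccc9)c6c5O[C@H](c8ccc(OCc9ccccc9)c(OCc9ccccc9)c8)[C@H](O[Si](C)(C)C(C)(C)C)C6)c2c(OCc9ccccc9)cc(OCc9ccccc9)cc21 | intermediate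
23 | 2-O-acetate of 22, C2 anomers | O1[C@H](c8ccc(OCc9ccccc9)c(OCc9ccccc9)c8)[C@H](OCc9ccccc9)[C@@H](c3c(OCc9ccccc9)cc(OCc9ccccc9)c4c3OC(OC(C)=O)[C@H](O[Si](C)(C)C(C)(C)C)[C@H]4c5c(OCc9ccccc9)cc(OCc9ccccc9)c6c5O[C@H](c8ccc(OCc9ccccc9)c(OCc9ccccc9)c8)[C@H](O[Si](C)(C)C(C)(C)C)C6)c2c(OCc9ccccc9)cc(OCc9ccccc9)cc21 | intermediate
24 | 4-bromocatechol | Oc1ccc(Br)cc1O | starting material
25 | 4-bromo-1,2-bis(benzyloxy)benzene | Brc1ccc(OCc2ccccc2)c(OCc2ccccc2)c1 | intermediate
26 | [3,4-bis(benzyloxy)phenyl]lithium | [Li]c1ccc(OCc2ccccc2)c(OCc2ccccc2)c1 | intermediate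
27 | lithium [3,4-bis(benzyloxy)phenyl]triisopropoxyborate | [Li+].CC(C)O[B-](OC(C)C)(OC(C)C)c1ccc(OCc2ccccc2)c(OCc2ccccc2)c1 | intermediate
28 | potassium [3,4-bis(benzyloxy)phenyl]trifluoroborate | [K+].F[B-](F)(F)c1ccc(OCc2ccccc2)c(OCc2ccccc2)c1 | intermediate
29 | protected trimer, all units 2,3-cis-3,4-trans (4β→8), middle and bottom O3 as TBS ethers, top O3 benzylated | O1[C@H](c8ccc(OCc9ccccc9)c(OCc9ccccc9)c8)[C@H](OCc9ccccc9)[C@@H](c3c(OCc9ccccc9)cc(OCc9ccccc9)c4c3O[C@H](c8ccc(OCc9ccccc9)c(OCc9ccccc9)c8)[C@H](O[Si](C)(C)C(C)(C)C)[C@H]4c5c(OCc9ccccc9)cc(OCc9ccccc9)c6c5O[C@H](c8ccc(OCc9ccccc9)c(OCc9ccccc9)c8)[C@H](O[Si](C)(C)C(C)(C)C)C6)c2c(OCc9ccccc9)cc(OCc9ccccc9)cc21 | intermediate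
30 | protected trimer with free middle and bottom 3-OH | O1[C@H](c8ccc(OCc9ccccc9)c(OCc9ccccc9)c8)[C@H](OCc9ccccc9)[C@@H](c3c(OCc9ccccc9)cc(OCc9ccccc9)c4c3O[C@H](c8ccc(OCc9ccccc9)c(OCc9ccccc9)c8)[C@H](O)[C@H]4c5c(OCc9ccccc9)cc(OCc9ccccc9)c6c5O[C@H](c8ccc(OCc9ccccc9)c(OCc9ccccc9)c8)[C@H](O)C6)c2c(OCc9ccccc9)cc(OCc9ccccc9)cc21 | intermediate
31 | 3,4,5-tris(benzyloxy)benzoic acid | OC(=O)c1cc(OCc2ccccc2)c(OCc2ccccc2)c(OCc2ccccc2)c1 | starting material
32 | protected trimer bis(tri-O-benzylgallate) at middle and bottom O3 | O1[C@H](c8ccc(OCc9ccccc9)c(OCc9ccccc9)c8)[C@H](OCc9ccccc9)[C@@H](c3c(OCc9ccccc9)cc(OCc9ccccc9)c4c3O[C@H](c8ccc(OCc9ccccc9)c(OCc9ccccc9)c8)[C@H](OC(=O)c7cc(OCc9ccccc9)c(OCc9ccccc9)c(OCc9ccccc9)c7)[C@H]4c5c(OCc9ccccc9)cc(OCc9ccccc9)c6c5O[C@H](c8ccc(OCc9ccccc9)c(OCc9ccccc9)c8)[C@H](OC(=O)c7cc(OCc9ccccc9)c(OCc9ccccc9)c(OCc9ccccc9)c7)C6)c2c(OCc9ccccc9)cc(OCc9ccccc9)cc21 | intermediate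
33 | epicatechin-(4β→8)-epicatechin 3-O-gallate-(4β→8)-epicatechin 3-O-gallate | O=C(O[C@@H]1[C@@H](c2c(O)cc(O)c3c2O[C@H](c2ccc(O)c(O)c2)[C@H](OC(=O)c2cc(O)c(O)c(O)c2)C3)c2c(O)cc(O)c([C@H]3c4c(O)cc(O)cc4O[C@H](c4ccc(O)c(O)c4)[C@@H]3O)c2O[C@@H]1c1ccc(O)c(O)c1)c1cc(O)c(O)c(O)c1 | target

Total step count: 21. Longest linear sequence: 16 steps (steps 1–5, 9–15 and 18–21).

Steps most likely to fail

Step 11.
- Risk: attack of the alkoxide on the lactone carbonyl may be too slow. The base first turns the substrate into an extended enolate, and the carbonyl group sits next to the bulky flavanyl substituent. The opened chain may also relactonise, or lose the aroyl group by retro-Claisen cleavage, before it closes.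
- Fallback: this sets out from 4 and 11 and comes back at 18, and it takes the middle ring A from purchased 3,5-bis(benzyloxy)phenol instead of folding it. BF3·OEt2-catalysed alkylation of that phenol (in excess) with 4 should give, ortho to the hydroxyl group and from the β face, 3,5-bis(benzyloxy)-2-(penta-O-benzylepicatechin-4β-yl)phenol F1. EtMgBr converts it into its bromomagnesium phenolate F2. In toluene F2 adds through its only free ortho carbon to aldehyde 11 (magnesium-templated ortho-hydroxyalkylation of phenols) and gives carbinol 18 directly.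

Step 14.
- Risk: carbon–carbon bond formation at the crowded methide carbon may be slow enough for an internal hydride shift from a neighbouring benzyl ether to compete. The resident chirality of the two flavan units may also oppose the catalyst and erode facial selectivity.
- Fallback: this sets out from 18 and comes back at 23, and it replaces catalyst control by a robust cycloaddition, separation and substrate control.
 - The quinone methide 20 is trapped with ethyl vinyl ether (inverse-demand hetero-Diels–Alder reaction, pyridinium p-toluenesulfonate) to give the 2-ethoxy-4-arylchroman F3 as a mixture at C2 and C4.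
 - Acid-catalysed loss of ethanol gives the 4H-chromenes. Their C4 epimers are diastereomers because of the resident units, and they are separated to leave the 4β-aryl-4H-chromene F4.
 - Dimethyldioxirane attacks the enol ether anti to the pseudo-axial bottom unit to give the 2α,3α-epoxide F5.
 - Acetic acid opens it at C2 to the 2-acetoxychroman-3α-ol F6, and TBSOTf with 2,6-lutidine silylates O3 to give 23.

Step 18.
- Risk: the oxocarbenium ion may be captured by the electron-rich A rings of a second molecule, or lose its silyl group, faster than it accepts the aryl group. Delivery to the α face may also be incomplete.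
- Fallback: this sets out from 22 and 25 and comes back at 29, and it forms the C2–aryl bond at the aldehyde stage and the O1–C2 bond afterwards. Magnesium turns 25 into [3,4-bis(benzyloxy)phenyl]magnesium bromide F7. Used in excess, F7 adds to the open hydroxy aldehyde form of 22 under polar Felkin–Anh control by the non-chelating silyl ether and gives the 2,3-anti benzylic alcohol F8. Intramolecular Mitsunobu etherification (PPh3, diisopropyl azodicarboxylate) then closes O1–C2 with inversion, which turns the anti arrangement into the 2,3-cis ring of 29.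

Further compounds

F1 | step 11 | 3,5-bis(benzyloxy)-2-(penta-O-benzylepicatechin-4β-yl)phenol | O1[C@H](c8ccc(OCc9ccccc9)c(OCc9ccccc9)c8)[C@H](OCc9ccccc9)[C@@H](c3c(OCc9ccccc9)cc(OCc9ccccc9)cc3O)c2c(OCc9ccccc9)cc(OCc9ccccc9)cc21
F2 | step 11 | bromomagnesium phenolate of F1 | O1[C@H](c8ccc(OCc9ccccc9)c(OCc9ccccc9)c8)[C@H](OCc9ccccc9)[C@@H](c3c(OCc9ccccc9)cc(OCc9ccccc9)cc3O[Mg]Br)c2c(OCc9ccccc9)cc(OCc9ccccc9)cc21
F3 | step 14 | 2-ethoxy-4-(bottom-8-yl)-5,7-bis(benzyloxy)-8-(top-4β-yl)chroman, mixture at C2 and C4 | O1[C@H](c8ccc(OCc9ccccc9)c(OCc9ccccc9)c8)[C@H](OCc9ccccc9)[C@@H](c3c(OCc9ccccc9)cc(OCc9ccccc9)c4c3OC(OCC)CC4c5c(OCc9ccccc9)cc(OCc9ccccc9)c6c5O[C@H](c8ccc(OCc9ccccc9)c(OCc9ccccc9)c8)[C@H](O[Si](C)(C)C(C)(C)C)C6)c2c(OCc9ccccc9)cc(OCc9ccccc9)cc21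
F4 | step 14 | 4β-(bottom-8-yl)-5,7-bis(benzyloxy)-8-(top-4β-yl)-4H-chromene | O1[C@H](c8ccc(OCc9ccccc9)c(OCc9ccccc9)c8)[C@H](OCc9ccccc9)[C@@H](c3c(OCc9ccccc9)cc(OCc9ccccc9)c4c3OC=C[C@H]4c5c(OCc9ccccc9)cc(OCc9ccccc9)c6c5O[C@H](c8ccc(OCc9ccccc9)c(OCc9ccccc9)c8)[C@H](O[Si](C)(C)C(C)(C)C)C6)c2c(OCc9ccccc9)cc(OCc9ccccc9)cc21
F5 | step 14 | 2α,3α-epoxide of F4 | O1[C@H](c8ccc(OCc9ccccc9)c(OCc9ccccc9)c8)[C@H](OCc9ccccc9)[C@@H](c3c(OCc9ccccc9)cc(OCc9ccccc9)c4c3O[C@@H]7O[C@@H]7[C@H]4c5c(OCc9ccccc9)cc(OCc9ccccc9)c6c5O[C@H](c8ccc(OCc9ccccc9)c(OCc9ccccc9)c8)[C@H](O[Si](C)(C)C(C)(C)C)C6)c2c(OCc9ccccc9)cc(OCc9ccccc9)cc21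
F6 | step 14 | 2-acetoxy-4β-(bottom-8-yl)chroman-3α-ol, 3,4-trans | O1[C@H](c8ccc(OCc9ccccc9)c(OCc9ccccc9)c8)[C@H](OCc9ccccc9)[C@@H](c3c(OCc9ccccc9)cc(OCc9ccccc9)c4c3OC(OC(C)=O)[C@H](O)[C@H]4c5c(OCc9ccccc9)cc(OCc9ccccc9)c6c5O[C@H](c8ccc(OCc9ccccc9)c(OCc9ccccc9)c8)[C@H](O[Si](C)(C)C(C)(C)C)C6)c2c(OCc9ccccc9)cc(OCc9ccccc9)cc21
F7 | step 18 | [3,4-bis(benzyloxy)phenyl]magnesium bromide | Br[Mg]c1ccc(OCc2ccccc2)c(OCc2ccccc2)c1
F8 | step 18 | open-chain 2,3-anti benzylic alcohol with free O8a phenol, 3-OTBS and C4 as in 22 | O1[C@H](c8ccc(OCc9ccccc9)c(OCc9ccccc9)c8)[C@H](OCc9ccccc9)[C@@H](c3c(OCc9ccccc9)cc(OCc9ccccc9)c(c3O)[C@H](c5c(OCc9ccccc9)cc(OCc9ccccc9)c6c5O[C@H](c8ccc(OCc9ccccc9)c(OCc9ccccc9)c8)[C@H](O[Si](C)(C)C(C)(C)C)C6)[C@@H](O[Si](C)(C)C(C)(C)C)[C@@H](O)c8ccc(OCc9ccccc9)c(OCc9ccccc9)c8)c2c(OCc9ccccc9)cc(OCc9ccccc9)cc21
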